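The cyclohexene ring (C5–C10 of the spiro[4.5]dec-7-ene) is read as methyl propiolate (C7=C8–CO2Me) clamped between two arms of the quaternary spiro carbon C5: the neopentyl methylene C6 and the carbinol C9. A radical [4+2] annulation should join the alkyne to a cyclopentane carrying iodomethyl and formylmethyl groups on C5: the C6 radical adds to the alkyne (C6–C7) and the vinyl radical closes on the aldehyde (C8–C9). The precursor comes from cis,trans-nepetalactone, whose stereocenters become C1 and C4 and relay the side-chain methine and C5 (hydrogenation, ring-fusion allylation); C9 is finally fixed by reagent-controlled reduction of the derived enone.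

Key step: step 8

Remark on numbering: compounds 1–5 use cyclopenta[c]pyranone numbering; compounds 15–19 use spiro[4.5]dec-7-ene numbering (C1 methyl-bearing, C4 side-chain-bearing, C5 spiro, C6 CH2, C7=C8 with CO2Me on C8, C9 carbinol, C10 CH2).
Assumption: (4aS,7S,7aR)-nepetalactone, the main constituent of commercial catnip oil, is taken as a purchasable starting material.

Step 1
Reactants: 1 (4aS,7S,7aR)-nepetalactone
Product: 2 (4S,4aR,7S,7aR)-dihydronepetalactone
Conditions: H2 (1–3 atm), 5% Pd/SrCO3, EtOH, rt
Reagents that add atoms: none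
Why: Heterogeneous catalytic hydrogenation of the enol-lactone double bond should add hydrogen from the convex face of the cis-fused bicycle (the face of the two ring-fusion hydrogens), which places the C4 methyl on the concave side and sets the 4S centre, the future side-chain methine.

Step 2
Reactants: 2 (4S,4aR,7S,7aR)-dihydronepetalactone; 3 allyl bromide
Product: 5 (4S,4aR,7S,7aR)-7a-allyl-4,7-dimethylhexahydrocyclopenta[c]pyran-1(3H)-one, via lithium lactone enolate 4 (not isolated)
Conditions: LiN(i-Pr)2, THF, −78 °C; then 3, DMPU, −78 to −30 °C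
Reagents that add atoms: none
Why: Alkylation of the lactone enolate at the ring-fusion carbon creates the quaternary centre, and the allyl group should enter on the convex face in place of the former ring-fusion hydrogen, because the other face is screened by the C4 methine of the lactone ring and would lead to a strained trans-fused lactone, so that the allyl group ends cis to the C7 methyl and trans to the C4 carbon.

Step 3
Reactants: 5 (4S,4aR,7S,7aR)-7a-allyl-4,7-dimethylhexahydrocyclopenta[c]pyran-1(3H)-one
Product: 6 (S)-2-[(1R,2R,3S)-2-allyl-2-(hydroxymethyl)-3-methylcyclopentyl]propan-1-ol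
Conditions: LiAlH4, THF, 0 °C to reflux; aqueous NaOH work-up
Reagents that add atoms: none
Why: Hydride reduction of the lactone with LiAlH4 opens the ring to the 1,5-diol without touching a stereocenter or the allyl group.

Step 4
Reactants: 6 (S)-2-[(1R,2R,3S)-2-allyl-2-(hydroxymethyl)-3-methylcyclopentyl]propan-1-ol
Product: 7 (1R,2R,3S)-2-allyl-2-(iodomethyl)-1-[(S)-1-iodopropan-2-yl]-3-methylcyclopentane
Conditions: I2, PPh3, imidazole, toluene, 0 to 80 °C
Reagents that add atoms: iodine, II
Why: Appel-type iodination through the two oxyphosphonium ions, in which iodide displaces Ph3P=O at both primary carbons (the neopentyl one needs the heat and has no β-hydrogen to eliminate) and no stereogenic carbon is involved.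

Step 5
Reactants: 8 3-methylbutan-2-one; 9 1,1-dimethylhydrazine
Product: 10 3-methylbutan-2-one N,N-dimethylhydrazone
Conditions: AcOH (cat.), EtOH, reflux; distillation
Reagents that add atoms: none
Why: Acid-catalysed condensation of the ketone with the hydrazine should give the N,N-dimethylhydrazone, the precursor of the azaenolate.

Step 6
Reactants: 7 (1R,2R,3S)-2-allyl-2-(iodomethyl)-1-[(S)-1-iodopropan-2-yl]-3-methylcyclopentane; 10 3-methylbutan-2-one N,N-dimethylhydrazone
Product: 13 (R)-6-[(1R,2R,3S)-2-allyl-2-(iodomethyl)-3-methylcyclopentyl]-2-methylheptan-3-one, via lithio azaenolate 11 (not isolated), via alkylated hydrazone 12 (not isolated)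
Conditions: 10 (1.3 equiv), LiN(i-Pr)2 (1.3 equiv), THF, 0 °C; then 7, −78 °C to rt; then saturated aqueous oxalic acid, Et2O, rt
Reagents that add atoms: water, O
Why: Azaenolate alkylation, in which the hydrazone is deprotonated at its methyl group and the soft carbon nucleophile displaces only the unhindered primary iodide (the neopentyl iodide is inert to SN2 attack), followed by mild acid hydrolysis of the hydrazone to the isopropyl ketone with the side-chain methine untouched.

Step 7
Reactants: 13 (R)-6-[(1R,2R,3S)-2-allyl-2-(iodomethyl)-3-methylcyclopentyl]-2-methylheptan-3-one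
Product: 15 2-[(1R,2S,5R)-1-(iodomethyl)-2-methyl-5-[(R)-6-methyl-5-oxoheptan-2-yl]cyclopentyl]acetaldehyde, via ozonide 14 (not isolated)
Conditions: O3, CH2Cl2, −78 °C, stopped when the alkene is consumed; then PPh3, −78 °C to rt
Reagents that add atoms: ozone, [O-][O+]=O
Why: Ozonolysis of the terminal alkene with reductive work-up trims the allyl group to the formylmethyl arm, and the ketone and the neopentyl iodide should survive at −78 °C if the ozone stream is stopped at the end point.

Step 8
Reactants: 15 2-[(1R,2S,5R)-1-(iodomethyl)-2-methyl-5-[(R)-6-methyl-5-oxoheptan-2-yl]cyclopentyl]acetaldehyde; 16 methyl propiolate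
Product: 17 methyl (1S,4R,5S)-9-hydroxy-1-methyl-4-[(R)-6-methyl-5-oxoheptan-2-yl]spiro[4.5]dec-7-ene-8-carboxylate as a mixture of C9 epimers
Conditions: 16 (10 equiv), (Me3Si)3SiH (2 equiv) and AIBN (0.3 equiv) added by syringe pump over 8 h, PhH (0.02 M), 80 °C
Reagents that add atoms: none
Why: Proposed new method: chain mechanism – the silyl radical abstracts iodine from the neopentyl iodide, the C6 radical adds to the unsubstituted alkyne carbon of 16 (bond C6–C7), the linear α-carbomethoxy vinyl radical attacks the aldehyde carbon (bond C8–C9), and the alkoxy radical takes hydrogen from the silane, which carries the chain. The closest known reaction types are the Giese addition of alkyl iodides to propiolates, radical annulations in which the resulting vinyl radical closes on an alkene, and cyclizations of vinyl radicals onto aldehydes; their union with an aldehyde as terminator is what is new. The cyclohexene ring closes in a 6-exo-trig mode at the carbonyl carbon with the C7=C8 bond inside the ring, which the π-type vinyl radical can reach from either geometry. C9 is the only new stereocenter and no element of the substrate controls it reliably, because half-chair arrangements with C4 or C1 axial and the oxygen pseudo-equatorial or pseudo-axial lie close in energy, so it is reset in steps 9 and 10; C1, C4, C5 and the side-chain methine are not touched. The step needs chemoselectivity (addition to the alkyne before hydrogen transfer, ring closure before reduction or 1,5-hydrogen shift of the vinyl radical, the remote ketone left alone), which the substrate secures through a neopentyl radical that can neither eliminate nor close a four-membered ring and a short tether to the aldehyde, helped by excess alkyne and a slow hydrogen donor kept dilute.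

Step 9
Reactants: 17 methyl (1S,4R,5S)-9-hydroxy-1-methyl-4-[(R)-6-methyl-5-oxoheptan-2-yl]spiro[4.5]dec-7-ene-8-carboxylate as a mixture of C9 epimers
Product: 18 methyl (1S,4R,5S)-1-methyl-4-[(R)-6-methyl-5-oxoheptan-2-yl]-9-oxospiro[4.5]dec-7-ene-8-carboxylate
Conditions: Dess–Martin periodinane, NaHCO3, CH2Cl2, 0 °C to rt
Reagents that add atoms: none
Why: Dess–Martin oxidation should convert both carbinol epimers into one enone under buffered, non-enolizing conditions, which removes the uncontrolled centre and leaves the side-chain ketone and the other stereocenters alone.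

Step 10
Reactants: 18 methyl (1S,4R,5S)-1-methyl-4-[(R)-6-methyl-5-oxoheptan-2-yl]-9-oxospiro[4.5]dec-7-ene-8-carboxylate
Product: 19 methyl (1S,4R,5S,9S)-9-hydroxy-1-methyl-4-[(R)-6-methyl-5-oxoheptan-2-yl]spiro[4.5]dec-7-ene-8-carboxylate (CNP0116894.1)
Conditions: (R)-2-methyl-CBS-oxazaborolidine [(R)-1-methyl-3,3-diphenyltetrahydro-1H,3H-pyrrolo[1,2-c][1,3,2]oxazaborole] (0.2 equiv), catecholborane (1.5 equiv), toluene, −78 °C
Reagents that add atoms: none
Why: CBS reduction, in which the catalyst–borane complex binds the ring ketone anti to the larger alkenyl side (C8) and delivers hydride in a 1,2-sense to the face that gives 9S under catalyst control (the face that equatorial delivery anti to an axial C4 would also favour), while the hindered, non-conjugated isopropyl ketone should not react at −78 °C.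

Compound list
1 | (4aS,7S,7aR)-nepetalactone [(4aS,7S,7aR)-4,7-dimethyl-5,6,7,7a-tetrahydrocyclopenta[c]pyran-1(4aH)-one] | C[C@H]1CC[C@@H]2C(C)=COC(=O)[C@H]12 | starting material
2 | (4S,4aR,7S,7aR)-dihydronepetalactone [(4S,4aR,7S,7aR)-4,7-dimethylhexahydrocyclopenta[c]pyran-1(3H)-one] | C[C@H]1CC[C@@H]2[C@H](C)COC(=O)[C@H]12 | intermediate
3 | allyl bromide | C=CCBr | starting material
4 | lithium enolate of lactone 2 | C[C@H]1CC[C@@H]2[C@H](C)COC(O[Li])=C12 | intermediate
5 | (4S,4aR,7S,7aR)-7a-allyl-4,7-dimethylhexahydrocyclopenta[c]pyran-1(3H)-one | C[C@H]1CC[C@@H]2[C@H](C)COC(=O)[C@]12CC=C | intermediate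
6 | (S)-2-[(1R,2R,3S)-2-allyl-2-(hydroxymethyl)-3-methylcyclopentyl]propan-1-ol | C[C@H]1CC[C@H]([C@H](C)CO)[C@@]1(CO)CC=C | intermediate
7 | (1R,2R,3S)-2-allyl-2-(iodomethyl)-1-[(S)-1-iodopropan-2-yl]-3-methylcyclopentane | C[C@H]1CC[C@H]([C@H](C)CI)[C@@]1(CI)CC=C | intermediate
8 | 3-methylbutan-2-one | CC(=O)C(C)C | starting material
9 | 1,1-dimethylhydrazine | CN(C)N | starting material
10 | 3-methylbutan-2-one N,N-dimethylhydrazone | CC(=NN(C)C)C(C)C | intermediate
11 | lithio azaenolate of hydrazone 10 | C=C(C(C)C)N([Li])N(C)C | intermediate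
12 | N,N-dimethylhydrazone of ketone 13 | C[C@H]1CC[C@H]([C@H](C)CCC(=NN(C)C)C(C)C)[C@@]1(CI)CC=C | intermediate
13 | (R)-6-[(1R,2R,3S)-2-allyl-2-(iodomethyl)-3-methylcyclopentyl]-2-methylheptan-3-one | C[C@H]1CC[C@H]([C@H](C)CCC(=O)C(C)C)[C@@]1(CI)CC=C | intermediate
14 | ozonide (1,2,4-trioxolane) of alkene 13 | C[C@H]1CC[C@H]([C@H](C)CCC(=O)C(C)C)[C@@]1(CI)CC1OCOO1 | intermediate
15 | 2-[(1R,2S,5R)-1-(iodomethyl)-2-methyl-5-[(R)-6-methyl-5-oxoheptan-2-yl]cyclopentyl]acetaldehyde | C[C@H]1CC[C@H]([C@H](C)CCC(=O)C(C)C)[C@@]1(CI)CC=O | intermediate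
16 | methyl propiolate | C#CC(=O)OC | starting material
17 | methyl (1S,4R,5S)-9-hydroxy-1-methyl-4-[(R)-6-methyl-5-oxoheptan-2-yl]spiro[4.5]dec-7-ene-8-carboxylate, mixture of C9 epimers | COC(=O)C1=CC[C@@]2(CC1O)[C@@H]([C@H](C)CCC(=O)C(C)C)CC[C@@H]2C | intermediate
18 | methyl (1S,4R,5S)-1-methyl-4-[(R)-6-methyl-5-oxoheptan-2-yl]-9-oxospiro[4.5]dec-7-ene-8-carboxylate | COC(=O)C1=CC[C@@]2(CC1=O)[C@@H]([C@H](C)CCC(=O)C(C)C)CC[C@@H]2C | intermediate
19 | methyl (1S,4R,5S,9S)-9-hydroxy-1-methyl-4-[(R)-6-methyl-5-oxoheptan-2-yl]spiro[4.5]dec-7-ene-8-carboxylate | COC(=O)C1=CC[C@@]2(C[C@@H]1O)[C@@H]([C@H](C)CCC(=O)C(C)C)CC[C@@H]2C | target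

Total step count: 10. Longest linear sequence: 9 steps (steps 1–4 and 6–10; step 5 prepares the hydrazone).

Steps most likely to fail

Step 8 (Proposed new method; chemoselectivity of the cascade): hydrogen transfer to the vinyl radical, or its 1,5-hydrogen shift, may outrun closure onto the aldehyde, and the alkoxy radical may fragment, so that open-chain material results. The fallback uses known reactions, sets out from 15 and comes back at 17. Giese addition of 15 to 16 under ordinary tin hydride conditions (Bu3SnH at normal concentration, AIBN, PhH, 80 °C), which reduces the vinyl radical on purpose, should give methyl 4-[(1S,2S,5R)-2-methyl-5-[(R)-6-methyl-5-oxoheptan-2-yl]-1-(2-oxoethyl)cyclopentyl]but-2-enoate F1 as an E/Z mixture. PMe3 in t-BuOH/THF should then close the ring by an intramolecular Morita–Baylis–Hillman reaction (the phosphine adds to C7, the enolate attacks the aldehyde, loss of the phosphine restores C7=C8) to give 17.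

Step 4: substitution at the doubly flanked neopentyl carbon may stall, and the half-activated 1,5-diol may close to a tetrahydropyran. The fallback sets out from 6 and comes back at 7. Both hydroxyls are first capped at low temperature (Tf2O, pyridine, CH2Cl2, −78 to −20 °C) as the bis(trifluoromethanesulfonate) of diol 6 F2, so that no free hydroxyl remains to close a ring. The two sulfonates are then displaced in a Finkelstein reaction (NaI, DMF, rt to 50 °C) to give 7.

Step 10: the catalyst may also reduce the side-chain ketone, or facial control may be weak. The fallback sets out from 17 and comes back at 19 without the enone (steps 9 and 10 are not run). The C9 epimers of 17 are separated by chromatography; the 9S epimer is 19. The other epimer, methyl (1S,4R,5S,9R)-9-hydroxy-1-methyl-4-[(R)-6-methyl-5-oxoheptan-2-yl]spiro[4.5]dec-7-ene-8-carboxylate F3, undergoes Mitsunobu inversion (4-nitrobenzoic acid, PPh3, DIAD, THF, 0 °C) to methyl (1S,4R,5S,9S)-1-methyl-4-[(R)-6-methyl-5-oxoheptan-2-yl]-9-[(4-nitrobenzoyl)oxy]spiro[4.5]dec-7-ene-8-carboxylate F4. K2CO3 in MeOH at 0 °C then removes the ester to give 19.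

Further compounds
F1 | step 8 | methyl 4-[(1S,2S,5R)-2-methyl-5-[(R)-6-methyl-5-oxoheptan-2-yl]-1-(2-oxoethyl)cyclopentyl]but-2-enoate (E/Z mixture) | C[C@H]1CC[C@H]([C@H](C)CCC(=O)C(C)C)[C@@]1(CC=CC(=O)OC)CC=O
F2 | step 4 | bis(trifluoromethanesulfonate) of diol 6 | C[C@H]1CC[C@H]([C@H](C)COS(=O)(=O)C(F)(F)F)[C@@]1(COS(=O)(=O)C(F)(F)F)CC=C
F3 | step 10 | methyl (1S,4R,5S,9R)-9-hydroxy-1-methyl-4-[(R)-6-methyl-5-oxoheptan-2-yl]spiro[4.5]dec-7-ene-8-carboxylate | COC(=O)C1=CC[C@@]2(C[C@H]1O)[C@@H]([C@H](C)CCC(=O)C(C)C)CC[C@@H]2C
F4 | step 10 | methyl (1S,4R,5S,9S)-1-methyl-4-[(R)-6-methyl-5-oxoheptan-2-yl]-9-[(4-nitrobenzoyl)oxy]spiro[4.5]dec-7-ene-8-carboxylate | COC(=O)C1=CC[C@@]2(C[C@@H]1OC(=O)c1ccc(cc1)[N+](=O)[O-])[C@@H]([C@H](C)CCC(=O)C(C)C)CC[C@@H]2C
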